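The numbers are those of an exercise; the result is computed.

The easy step came first: free catalyst turns substrate into open intermediate at a pace I could read from the charge. The harder question for the next run was whether to charge the partner at once or feed it in.

| setting | west | east | south | south-west |
|---|---|---|---|---|
| substrate | 0.10 M | 0.10 M | 0.10 M | 0.10 M |
| partner | 0.0900 M | 0.0900 M | 0.0900 M | 0.0900 M (fed, over 3.00 h) |
| free catalyst | 1.7 mM | 1.7 mM | 1.7 mM | 1.7 mM |
| time | 3.0 h |  | 3.0 h | 3.0 h |
| remark | a tube with plug flow, the mixed feed as stated, residence time 3.0 h | a single well-mixed tank run continuously and read at steady state, 3.0 h in it on average | everything together in a closed stirred flask, run for 3.0 h | all but partner at the start; partner goes in evenly over 3.00 h, the run ends at 3.0 h |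

    substrate + free catalyst → free catalyst + open intermediate (k1 = 0.119 M⁻¹ s⁻¹)
    substrate + target → side product (k2 = 0.00478 M⁻¹ s⁻¹)
    partner + catalyst intermediate → free catalyst + target (k3 = 1.41 M⁻¹ s⁻¹)
    free catalyst + open intermediate ⇌ catalyst intermediate (K4 = 4.24 M⁻¹, k4 = 0.121 M⁻¹ s⁻¹)

* the set-up with the highest amount of open intermediate at the outlet or at the end, in percent of the substrate put in ("none" if the first two lie within 2 percentage points) (west / east / south / south-west / none)
* amount of open intermediate at the outlet or at the end, in percent of the substrate put in, west
* amount of open intermediate at the outlet or at the end, in percent of the substrate put in, east
* amount of open intermediate at the outlet or at the end, in percent of the substrate put in, south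
* amount of open intermediate at the outlet or at the end, in percent of the substrate put in, south-west

- in percentages every species weighs as the substrate in it: one side product counts as two
- the stated concentrations are those of everything mixed, before any reaction; amounts are the same in each set-up
- the feed brings no volume worth counting
- run time (west): 3.0 h

I kept free catalyst at its charge, which makes substrate loss by the first step and binding of open intermediate pseudo-first-order. Substrate then goes at 0.728 h⁻¹, and open intermediate binds at 0.741 h⁻¹, about the same pace. Catalyst intermediate falls back with a half-life of 24.3 s, short against 3.0 h, so I counted it as steady. Open intermediate once bound then goes on to target if the partner catches the catalyst intermediate, and otherwise it falls back.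

The quantity I carried was the crossing level, the fraction of the partner charge at which catalyst intermediate goes on to target as often as it falls back: 22.5 %. At a partner fraction x the capture share is x/(x + crossing). Far above the crossing, binding is the rate-limiting step of the loss; far below it, the partner step is.

With the whole charge present the share is 81.6 %. Feeding puts in, on average, half of the charge, so the share is 69.0 %, which is lower. I ignored the side step and the partner used, so these figures are rough. Made-and-lost arithmetic gave 29.8 % for south, and the same for the tube west. The tank east gave 24.4 %, and south-west gave 34.7 %. I would have run south-west.

The forecast chose south-west too, with 33.5 % for west, 26.8 % for east, 33.5 % for south and 40 % for south-west, each higher than my figure for that set-up. Its ground was that dosing “slows consumption of the open intermediate while substrate is still converting”.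

The simulation gave 27.7 % for west, 21.2 % for east, 27.7 % for south and 35.5 % for south-west, so south-west led. At 1.50 h partner read 32.2 % of its charge in south-west and 73.1 % in south, both above the crossing of 22.5 %. Those readings put the capture share at 58.9 % in south-west, lower than the 76.5 % in south, and open intermediate stood at 46.7 % against 39.0 %.

A neighbour of south-west was charged with 0.23 M of partner, which moves the crossing down to 8.80 % of that charge. Half of it delivered, on average, gives a share of 85.0 % and a reckoned 28.6 % of open intermediate in that neighbour; the simulation gave 24.6 % there.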